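The target is cut at the C4–C5 bond of the spiro γ-lactone. The feature used is the spiro atom C5: it is common to ring A (C5–C10), ring B (C1–C5, C10) and the lactone, and the lactone ties it to C4 directly and to the carbonyl C18 through C19 and the ring oxygen, so that C4 and the C5–H bond of a ring-A ester stand 1,5 to each other. A dirhodium carbenoid at C4 inserts into that tertiary C–H bond with retention, which closes the lactone and makes the quaternary centre in one operation. The precursor is a fully substituted ring-A cyclohexane whose C19 hydroxymethyl arm carries a diazo(diethoxyphosphoryl)acetate; the phosphonate later closes ring B.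

Key step: step 22

Remark (numbering and faces): ring A = C5–C10 (C7 bears OAc, C8 the methyl C17, C9 the methyl C20 and C11); ring B = C1–C5, C10; ring C = C1, C16, C13, C12, C11, C9, C10; lactone = C4, C18(=O), O, C19, C5. β is the face of ring A that carries C19.

Remark (structures): in 30 and 31 the centres C5, C7, C8, C9 and C10 have the configuration of the target (C19, C1, C20, C17 and the 7-oxygen β; C11 α). C4 of 31 should form as a mixture of epimers; one is drawn, and the centre is lost in step 25.

Remark (design): the C7 acetate is put on before ring B exists, because the 7β oxygen becomes axial and flanked by C19 and C20 once the decalin is closed.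

Assumption: 1, 2, 4, 16 and 28 are taken as commercially available.

Step 1
Reactants: 1 5-hydroxyfuran-2(5H)-one; 2 (1S,2R,5S)-(+)-menthol
Product: 3 (5S)-5-[(1S,2R,5S)-menthyloxy]furan-2(5H)-one
Conditions: TsOH (cat.), toluene, reflux with water separation; crystallisation from petroleum ether, mother liquor re-equilibrated with acid and recrystallised
Reagents that add atoms: none
Why: Acid-catalysed acetal exchange of the hemiacylal with the alcohol; the two C5 epimers should interconvert under the acid and the less soluble (5S) diastereomer is removed by crystallisation, which sets the acetal centre that later controls C5 and C10 of ring A.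

Step 2
Reactants: 4 (E)-pent-3-en-2-one
Product: 5 (E)-2-(triisopropylsilyloxy)penta-1,3-diene
Conditions: i-Pr3SiOTf, Et3N, Et2O, 0 °C
Reagents that add atoms: triisopropylsilyl trifluoromethanesulfonate, CC(C)[Si](OS(=O)(=O)C(F)(F)F)(C(C)C)C(C)C
Why: Soft enolisation and O-silylation on the methyl side of the ketone should give the cross-conjugated 2-silyloxy diene with the E alkene untouched; the bulky silyl group lets the enol ether survive steps 3 to 9 as a masked C7 ketone.

Step 3
Reactants: 3 (5S)-5-menthyloxyfuranone; 5 silyloxy diene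
Product: 6 cis-fused lactone acetal (Diels–Alder adduct; lactone carbonyl C1 on C10 and acetal carbon C19 on C5, both β; C7 silyl enol ether; C9 methyl β)
Conditions: toluene, 110 °C, sealed vessel, 2,6-di-tert-butyl-4-methylphenol (cat.)
Reagents that add atoms: none
Why: Thermal Diels–Alder reaction: the terminus C6 next to the silyloxy carbon (largest HOMO coefficient) should bond to the β-carbon of the butenolide so that C7 ends para to C10; the diene adds anti to the menthyloxy group, which fixes C5 and C10 (cis, absolute), and the endo transition state puts the C9 methyl β (erased in step 10).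

Step 4
Reactants: 6 lactone acetal
Product: 8 cis-fused γ-lactone (C1 carbonyl on C10 and C19 methylene on C5), via hydroxy acid 7 (not isolated)
Conditions: NaOH (aq), NaBH4, MeOH/THF, 0 °C to rt; then 1 M HCl to pH 4, 0 °C
Reagents that add atoms: sodium hydroxide, [Na+].[OH-] (its oxygen can be exchanged into the lactone carbonyl)
Why: Saponification of the acyl acetal releases menthol and the C19 aldehyde, which borohydride should reduce at once, before C5 can epimerise; the cis γ-hydroxy acid relactonises on mild acidification, and no stereocentre is formed.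

Step 5
Reactants: 8 γ-lactone
Product: 10 hydroxy (E)-enoate (C10 bears CH=CH–CO2Et and C5 bears CH2OH), via lactol 9 (not isolated)
Conditions: i-Bu2AlH, CH2Cl2, −78 °C; then Ph3P=CHCO2Et, −78 °C to rt
Reagents that add atoms: ethyl (triphenylphosphoranylidene)acetate, CCOC(=O)C=P(c1ccccc1)(c1ccccc1)c1ccccc1
Why: Half-reduction of the lactone and Wittig olefination of the open hydroxy aldehyde form of the lactol with a stabilised ylide should give the E enoate and add C2 and C3; no stereocentre is formed.

Step 6
Reactants: 10 hydroxy enoate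
Product: 11 C19 triethylsilyl ether
Conditions: Et3SiCl, imidazole, CH2Cl2, 0 °C
Reagents that add atoms: chlorotriethylsilane, CC[Si](Cl)(CC)CC
Why: Silylation of the primary alcohol, done at once so that the hydroxyl cannot add back to the enoate (oxa-Michael), with a group that can later be removed beside a tert-butyldimethylsilyl ether.

Step 7
Reactants: 11 enoate
Product: 12 saturated ethyl ester
Conditions: H2 (1 atm), Pd/C (5%), EtOAc, rt
Reagents that add atoms: none
Why: Heterogeneous hydrogenation; the disubstituted conjugated alkene should be reduced much faster than the trisubstituted, hindered silyl enol ether.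

Step 8
Reactants: 12 ester
Product: 13 C3 primary alcohol
Conditions: LiAlH4, THF, 0 °C
Reagents that add atoms: none
Why: Hydride reduction of the ester; silyl ethers and the silyl enol ether are inert to LiAlH4.

Step 9
Reactants: 13 alcohol
Product: 14 C3 tert-butyldimethylsilyl ether
Conditions: t-BuMe2SiCl, imidazole, DMF, rt
Reagents that add atoms: tert-butyl(chloro)dimethylsilane, CC(C)(C)[Si](C)(C)Cl
Why: Standard silylation of a primary alcohol.

Step 10
Reactants: 14 silyl enol ether
Product: 15 ring-A enone (C7 ketone, C8=C9 with the C9 methyl; C5 and C10 arms cis, β)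
Conditions: Pd(OAc)2 (1.1 equiv), MeCN, 40 °C
Reagents that add atoms: none
Why: Saegusa–Ito oxidation; palladation of the enol ether at C8 and syn β-hydride elimination of H9 can only give the C8=C9 enone, which removes the C9 stereocentre and unmasks the acceptor for step 14.

Step 11
Reactants: 16 2-bromofuran-3-carboxylic acid
Product: 17 2-bromo-N-methoxy-N-methylfuran-3-carboxamide
Conditions: 1,1′-carbonyldiimidazole, CH2Cl2, rt; then MeNH(OMe)·HCl
Reagents that add atoms: N,O-dimethylhydroxylamine hydrochloride, CNOC.Cl
Why: Amide coupling through the acyl imidazolide.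

Step 12
Reactants: 17 amide
Product: 18 1-(2-bromofuran-3-yl)ethan-1-one
Conditions: MeMgBr, THF, 0 °C
Reagents that add atoms: methylmagnesium bromide, C[Mg]Br
Why: Weinreb ketone synthesis; the chelated tetrahedral intermediate stops at the ketone, and methylmagnesium bromide is a poor partner for bromine–magnesium exchange at this temperature.

Step 13
Reactants: 18 methyl ketone
Product: 19 [1-(2-bromofuran-3-yl)ethenyl]oxy(tert-butyl)dimethylsilane
Conditions: t-BuMe2SiOTf, Et3N, CH2Cl2, 0 °C
Reagents that add atoms: tert-butyldimethylsilyl trifluoromethanesulfonate, CC(C)(C)[Si](C)(C)OS(=O)(=O)C(F)(F)F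
Why: Soft enolisation and O-silylation of the methyl ketone.

Step 14
Reactants: 15 enone; 19 silyl enol ether
Product: 20 Michael adduct as C7 tert-butyldimethylsilyl enol ether (C9 quaternary: C20 β, C11 arm α)
Conditions: Tf2NH (5 mol %), CH2Cl2, −78 to −40 °C
Reagents that add atoms: none
Why: Mukaiyama–Michael addition under silyl-transfer catalysis (t-BuMe2SiNTf2 forms in the flask); A(1,2) strain with the C9 methyl holds the C10 chain pseudoaxial, so the nucleophile should attack C9 axially from the opposite, α face, and silyl transfer delivers the C7 enol ether regiospecifically.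

Step 15
Reactants: 20 silyl enol ether
Product: 23 α-methylene ketone (C8=C17H2), via Mannich base 21 (not isolated), via trimethylammonium iodide 22 (not isolated)
Conditions: Me2N=CH2 chloride, CH2Cl2, rt; then MeI; then NaHCO3 (aq), CH2Cl2
Reagents that add atoms: dimethyl(methylidene)ammonium chloride, C=[N+](C)C.[Cl-]
Why: Mannich reaction of the regiodefined silyl enol ether with the iminium salt, N-methylation and mild E1cB elimination (α-methylenation) should place C17 on C8 only; no stereocentre is formed.

Step 16
Reactants: 23 α-methylene ketone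
Product: 24 C7 ketone with C17 β on C8
Conditions: H2 (1 atm), [Ir(cod)(PCy3)(py)]PF6 (5 mol %), CH2Cl2, rt
Reagents that add atoms: none
Why: Carbonyl-directed homogeneous hydrogenation; the cationic iridium centre can bind the C12 carbonyl of the α-oriented C11 arm together with the exocyclic alkene, while the β face is screened by C20 and the C1 chain, so hydrogen should add to C8 from the α face and leave C17 β; this catalyst does not touch the aryl bromide or the furan.

Step 17
Reactants: 24 ketone
Product: 25 7β-alcohol
Conditions: NaBH4, MeOH/THF, −40 °C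
Reagents that add atoms: none
Why: Borohydride reduction of the cyclohexanone in preference to the deactivated, neopentyl 3-furyl ketone; in the chair with C17 equatorial the β face of C7 is blocked by axial C19 and C20, so hydride should enter from the α face and give the 7β alcohol, cis to C17.

Step 18
Reactants: 25 alcohol
Product: 26 7β-acetate
Conditions: Ac2O, 4-(dimethylamino)pyridine (cat.), pyridine, CH2Cl2, rt
Reagents that add atoms: acetic anhydride, CC(=O)OC(C)=O
Why: Nucleophile-catalysed acetylation of a secondary alcohol that is still unhindered in the flexible monocycle.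

Step 19
Reactants: 26 acetate
Product: 27 C19 primary alcohol
Conditions: pyridinium p-toluenesulfonate (cat.), MeOH/CH2Cl2, 0 °C
Reagents that add atoms: none
Why: Acid-catalysed methanolysis should remove the primary triethylsilyl ether much faster than the tert-butyldimethylsilyl ether; the acetate is not affected.

Step 20
Reactants: 27 alcohol; 28 diethylphosphonoacetic acid
Product: 29 C19 (diethoxyphosphoryl)acetate
Conditions: N,N′-dicyclohexylcarbodiimide, 4-(dimethylamino)pyridine (cat.), CH2Cl2, 0 °C to rt
Reagents that add atoms: none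
Why: Steglich esterification of the primary alcohol.

Step 21
Reactants: 29 phosphonoacetate
Product: 30 ring-A cyclohexylmethyl diazo(diethoxyphosphoryl)acetate (precursor of the key step)
Conditions: 4-acetamidobenzenesulfonyl azide, DBU, MeCN, 0 °C
Reagents that add atoms: 4-acetamidobenzenesulfonyl azide, CC(=O)Nc1ccc(cc1)S(=O)(=O)N=[N+]=[N-]
Why: Regitz diazo transfer to the doubly activated methylene group; the C11 methylene next to the ketone is not acidic enough to react.

Step 22
Reactants: 30 diazo(phosphono)acetate
Product: 31 spiro α-phosphono-γ-lactone on ring A (C5 quaternary: C19 β, C4 α)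
Conditions: Rh2(OAc)4 (2 mol %), ClCH2CH2Cl, reflux, slow addition of 30
Reagents that add atoms: none
Why: Dirhodium tetraacetate strips dinitrogen from 30 to give an electrophilic carbenoid at C4, which inserts into the C5–H bond through a concerted, three-centre, hydride-transfer-like transition state, so that C4–C5 forms on the face that held the hydrogen. The closest known reaction type is the dirhodium-catalysed 1,5 C–H insertion of alkyl diazo(dialkoxyphosphoryl)acetates into tertiary C–H bonds, which gives α-phosphono-γ-butyrolactones. The one ring closed is the five-membered lactone (C4, C18, O, C19, C5); it closes by 1,5-insertion through a six-membered transition state that includes the migrating hydrogen, and it ends spiro-fused to ring A. The new quaternary centre C5 is controlled by the C5 configuration already present in 30, because insertion goes with retention (C19 stays β, C4 takes the α position of the hydrogen); C4 is not controlled and is erased in step 25. The step needs site selectivity for C5–H over the 1,6-placed C10–H and C6–H2 and chemoselectivity over the furan and the C12 carbonyl. The preference for five-membered ring closure, the tertiary, undeactivated C5–H bond, the low electrophilicity of the doubly stabilised carbenoid and the electron-poor brominated furan should secure both.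

Step 23
Reactants: 31 spirolactone
Product: 32 C3 primary alcohol
Conditions: HF·pyridine, pyridine/THF, 0 °C to rt
Reagents that add atoms: none
Why: Fluoride-mediated desilylation under buffered, weakly acidic conditions that leave the α-phosphono lactone and the acetate alone.

Step 24
Reactants: 32 alcohol
Product: 33 C3 aldehyde
Conditions: Dess–Martin periodinane, NaHCO3, CH2Cl2, 0 °C to rt
Reagents that add atoms: none
Why: Dess–Martin oxidation of the primary alcohol to the aldehyde under buffered, non-epimerising conditions.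

Step 25
Reactants: 33 aldehyde
Product: 34 ring-A/ring-B bicycle with the C3=C4 alkylidene lactone
Conditions: LiCl, DBU, MeCN, rt, high dilution
Reagents that add atoms: none
Why: Intramolecular Horner–Wadsworth–Emmons reaction under LiCl/amine conditions; only the phosphonate is acidic enough to be deprotonated, the aldehyde is far more electrophilic than the C12 ketone, and the six-membered ring B closes with the C3=C4 alkene, both C4 epimers converging.

Step 26
Reactants: 34 alkylidene lactone
Product: 35 C2 ketone (ene-dione C18(=O)–C4=C3–C2=O)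
Conditions: Rh2(C6H10NO)4 (dirhodium tetrakis(caprolactamate), 1 mol %), t-BuOOH (70% in water), ClCH2CH2Cl, 40 °C
Reagents that add atoms: tert-butyl hydroperoxide, CC(C)(C)OO
Why: Allylic oxidation by tert-butylperoxyl radicals; C2 carries the only allylic C–H bonds of the C3=C4 alkene (C5 is quaternary), so this γ-oxidation of an unsaturated ester should give the ene-dione regiospecifically.

Step 27
Reactants: 35 ene-dione
Product: 36 tetracyclic ketone (ring C closed by the C1–C16 bond; H1 β, furan equatorial)
Conditions: Pd2(dba)3 (dba = dibenzylideneacetone; 5 mol %), Xantphos (12 mol %), K3PO4, toluene, 90 °C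
Reagents that add atoms: none
Why: Palladium-catalysed intramolecular α-arylation of a ketone enolate; zerovalent palladium inserts into the activated C16–Br bond, the C1 enolate (the only enolisable position of the C2 ketone) binds, and reductive elimination closes the seven-membered ring C; the epimerisable C1 centre should settle in the trans-fused arrangement with the furan equatorial.

Step 28
Reactants: 36 tetracyclic ketone
Product: 37 target CNP0182929.1 (C1 S, C2 S, C5 S, C7 R, C8 S, C9 R, C10 R)
Conditions: NaBH4, CeCl3·7H2O, MeOH, −78 °C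
Reagents that add atoms: none
Why: Luche reduction; it is 1,2-selective for the enone carbonyl over the furan-conjugated C12 ketone, and axial attack of hydride on C2 from the α face should give the equatorial 2β alcohol, trans to the furan on C1.

Compound list
1 | 5-hydroxyfuran-2(5H)-one | OC1OC(=O)C=C1 | starting material
2 | (1S,2R,5S)-(+)-menthol | CC(C)[C@H]1CC[C@H](C)C[C@@H]1O | starting material
3 | (5S)-5-[(1S,2R,5S)-menthyloxy]furan-2(5H)-one | O=C1C=C[C@@H](O[C@H]2C[C@@H](C)CC[C@@H]2C(C)C)O1 | intermediate
4 | (E)-pent-3-en-2-one | C/C=C/C(C)=O | starting material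
5 | (E)-2-(triisopropylsilyloxy)penta-1,3-diene | C=C(O[Si](C(C)C)(C(C)C)C(C)C)/C=C/C | intermediate
6 | cis-fused lactone acetal, C7 triisopropylsilyl enol ether, C9 methyl β, menthyloxy anti to ring A | O=C1O[C@H](O[C@H]3C[C@@H](C)CC[C@@H]3C(C)C)[C@H]2CC(O[Si](C(C)C)(C(C)C)C(C)C)=C[C@@H](C)[C@@H]12 | intermediate
7 | hydroxy acid (C1 carboxylic acid on C10, C19 hydroxymethyl on C5, cis) | OC[C@H]1CC(O[Si](C(C)C)(C(C)C)C(C)C)=C[C@@H](C)[C@H]1C(O)=O | intermediate
8 | cis-fused γ-lactone (C1 carbonyl, C19 methylene) | O=C1OC[C@H]2CC(O[Si](C(C)C)(C(C)C)C(C)C)=C[C@@H](C)[C@@H]12 | intermediate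
9 | lactol (anomers) | OC1OC[C@H]2CC(O[Si](C(C)C)(C(C)C)C(C)C)=C[C@@H](C)[C@@H]12 | intermediate
10 | hydroxy (E)-enoate | OC[C@H]1CC(O[Si](C(C)C)(C(C)C)C(C)C)=C[C@@H](C)[C@H]1/C=C/C(=O)OCC | intermediate
11 | C19 triethylsilyl ether of 10 | CC[Si](CC)(CC)OC[C@H]1CC(O[Si](C(C)C)(C(C)C)C(C)C)=C[C@@H](C)[C@H]1/C=C/C(=O)OCC | intermediate
12 | saturated ethyl ester | CC[Si](CC)(CC)OC[C@H]1CC(O[Si](C(C)C)(C(C)C)C(C)C)=C[C@@H](C)[C@H]1CCC(=O)OCC | intermediate
13 | C3 alcohol | CC[Si](CC)(CC)OC[C@H]1CC(O[Si](C(C)C)(C(C)C)C(C)C)=C[C@@H](C)[C@H]1CCCO | intermediate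
14 | C3 tert-butyldimethylsilyl ether, C19 triethylsilyl ether, C7 triisopropylsilyl enol ether | CC[Si](CC)(CC)OC[C@H]1CC(O[Si](C(C)C)(C(C)C)C(C)C)=C[C@@H](C)[C@H]1CCCO[Si](C)(C)C(C)(C)C | intermediate
15 | ring-A enone, C5 and C10 arms cis (β) | O=C1C[C@H](CO[Si](CC)(CC)CC)[C@H](CCCO[Si](C)(C)C(C)(C)C)C(C)=C1 | intermediate
16 | 2-bromofuran-3-carboxylic acid | OC(=O)c1ccoc1Br | starting material
17 | 2-bromo-N-methoxy-N-methylfuran-3-carboxamide | CON(C)C(=O)c1ccoc1Br | intermediate
18 | 1-(2-bromofuran-3-yl)ethan-1-one | CC(=O)c1ccoc1Br | intermediate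
19 | [1-(2-bromofuran-3-yl)ethenyl]oxy(tert-butyl)dimethylsilane | C=C(O[Si](C)(C)C(C)(C)C)c1ccoc1Br | intermediate
20 | Michael adduct, C7 silyl enol ether; C9: C20 β, C11 α | CC(C)(C)[Si](C)(C)OC1=C[C@](C)(CC(=O)c2ccoc2Br)[C@@H](CCCO[Si](C)(C)C(C)(C)C)[C@@H](CO[Si](CC)(CC)CC)C1 | intermediate
21 | Mannich base (C8 dimethylaminomethyl ketone, C8 epimers) | O=C1C[C@H](CO[Si](CC)(CC)CC)[C@H](CCCO[Si](C)(C)C(C)(C)C)[C@@](C)(CC(=O)c2ccoc2Br)C1CN(C)C | intermediate
22 | trimethylammonium iodide of 21 | O=C1C[C@H](CO[Si](CC)(CC)CC)[C@H](CCCO[Si](C)(C)C(C)(C)C)[C@@](C)(CC(=O)c2ccoc2Br)C1C[N+](C)(C)C.[I-] | intermediate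
23 | α-methylene ketone | O=C1C[C@H](CO[Si](CC)(CC)CC)[C@H](CCCO[Si](C)(C)C(C)(C)C)[C@@](C)(CC(=O)c2ccoc2Br)C1=C | intermediate
24 | C7 ketone, C17 β | O=C1C[C@H](CO[Si](CC)(CC)CC)[C@H](CCCO[Si](C)(C)C(C)(C)C)[C@@](C)(CC(=O)c2ccoc2Br)[C@@H]1C | intermediate
25 | 7β-alcohol | O[C@@H]1C[C@H](CO[Si](CC)(CC)CC)[C@H](CCCO[Si](C)(C)C(C)(C)C)[C@@](C)(CC(=O)c2ccoc2Br)[C@@H]1C | intermediate
26 | 7β-acetate | CC(=O)O[C@@H]1C[C@H](CO[Si](CC)(CC)CC)[C@H](CCCO[Si](C)(C)C(C)(C)C)[C@@](C)(CC(=O)c2ccoc2Br)[C@@H]1C | intermediate
27 | C19 alcohol | CC(=O)O[C@@H]1C[C@H](CO)[C@H](CCCO[Si](C)(C)C(C)(C)C)[C@@](C)(CC(=O)c2ccoc2Br)[C@@H]1C | intermediate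
28 | diethylphosphonoacetic acid | CCOP(=O)(CC(=O)O)OCC | starting material
29 | C19 (diethoxyphosphoryl)acetate | CC(=O)O[C@@H]1C[C@H](COC(=O)CP(=O)(OCC)OCC)[C@H](CCCO[Si](C)(C)C(C)(C)C)[C@@](C)(CC(=O)c2ccoc2Br)[C@@H]1C | intermediate
30 | ring-A cyclohexylmethyl diazo(diethoxyphosphoryl)acetate | CC(=O)O[C@@H]1C[C@H](COC(=O)C(=[N+]=[N-])P(=O)(OCC)OCC)[C@H](CCCO[Si](C)(C)C(C)(C)C)[C@@](C)(CC(=O)c2ccoc2Br)[C@@H]1C | intermediate
31 | spiro α-phosphono-γ-lactone on ring A | CC(=O)O[C@@H]1C[C@]2(COC(=O)[C@@H]2P(=O)(OCC)OCC)[C@H](CCCO[Si](C)(C)C(C)(C)C)[C@@](C)(CC(=O)c3ccoc3Br)[C@@H]1C | intermediate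
32 | C3 alcohol of the spirolactone | CC(=O)O[C@@H]1C[C@]2(COC(=O)[C@@H]2P(=O)(OCC)OCC)[C@H](CCCO)[C@@](C)(CC(=O)c3ccoc3Br)[C@@H]1C | intermediate
33 | C3 aldehyde | CC(=O)O[C@@H]1C[C@]2(COC(=O)[C@@H]2P(=O)(OCC)OCC)[C@H](CCC=O)[C@@](C)(CC(=O)c3ccoc3Br)[C@@H]1C | intermediate
34 | trans-fused ring-A/ring-B bicycle, C3=C4 alkylidene spirolactone | CC(=O)O[C@@H]1C[C@@]23COC(=O)C2=CCC[C@@H]3[C@@](C)(CC(=O)c4ccoc4Br)[C@@H]1C | intermediate
35 | C2 ketone (ene-dione) | CC(=O)O[C@@H]1C[C@@]23COC(=O)C2=CC(=O)C[C@@H]3[C@@](C)(CC(=O)c4ccoc4Br)[C@@H]1C | intermediate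
36 | tetracyclic C2 ketone, ring C closed | CC(=O)O[C@@H]1C[C@@]23COC(=O)C2=CC(=O)[C@H]2c4occc4C(=O)C[C@@](C)([C@@H]1C)[C@@H]23 | intermediate
37 | CNP0182929.1 | CC(=O)O[C@@H]1C[C@@]23COC(=O)C2=C[C@H](O)[C@H]2c4occc4C(=O)C[C@@](C)([C@@H]1C)[C@@H]23 | target

Total step count: 28. Longest linear sequence: 24 steps (steps 1, 3 to 10 and 14 to 28).

Steps most likely to fail

Step 22. The doubly stabilised carbenoid may react too slowly with the flanked tertiary C5–H bond, so that carbene dimerisation, attack on the furan or on the C12 carbonyl oxygen, or 1,6-insertion at C10–H takes over. The fallback uses a malonyl carbenoid and closes ring B by condensation–decarboxylation in place of the olefination. It would set out from alcohol 27, which is esterified (N,N′-dicyclohexylcarbodiimide, 4-(dimethylamino)pyridine) with 2-(trimethylsilyl)ethyl hydrogen malonate to the mixed malonate F1. Diazo transfer (4-acetamidobenzenesulfonyl azide, Et3N) gives the diazomalonate F2, whose more electrophilic carbenoid (Rh2(OAc)4, CH2Cl2, reflux) should insert into C5–H to give the spiro α-[2-(trimethylsilyl)ethoxycarbonyl] lactone F3. Bu4NF removes the silylethyl ester and the C3 silyl ether in one operation to give the spiro α-carboxy lactone alcohol F4, and Dess–Martin oxidation gives the aldehyde acid F5. Piperidine in pyridine at 80 °C then closes ring B by an intramolecular Doebner–Knoevenagel condensation with loss of CO2, and the route is rejoined at 34.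

Step 14. The weakly nucleophilic aryl ketone enol ether may fail to attack the hindered, fully substituted β-carbon C9, so that 1,2-addition at C7 (Mukaiyama aldol) or slow decomposition of the silyl enol ether wins. The fallback uses an ester donor and builds the ketone afterwards by acylation and decarboxylation. From enone 15, Mukaiyama–Michael addition of the far more nucleophilic ketene acetal 1-tert-butoxy-1-(tert-butyldimethylsilyloxy)ethene under the same catalysis gives the tert-butyl ester Michael adduct F6. Its lithium enolate (LiN(i-Pr)2, THF, −78 °C) is acylated with 2-bromofuran-3-carbonyl chloride (from 16 and oxalyl chloride) to the β-keto ester F7. Me3SiOTf with 2,6-lutidine cleaves the tert-butyl ester, the β-keto acid loses CO2 on buffered aqueous work-up at 40 °C, and the route is rejoined at 20.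

Step 26. Hydrogen abstraction from C2 of the electron-poor alkene may be slow, so that oxidation of the furan ring or of C11–H competes, or the reaction stops at the C2 tert-butyl peroxide. The fallback is a route through the allylic halide. From 34, Wohl–Ziegler bromination (N-bromosuccinimide, azobisisobutyronitrile, PhCF3, 80 °C) at the only allylic C–H position gives the C2 allylic bromide F8, and Kornblum oxidation (AgBF4, Me2SO; then Et3N) converts it into enone 35.

Further compounds
F1 | step 22 | C19 2-(trimethylsilyl)ethyl malonate of 27 | CC(=O)O[C@@H]1C[C@H](COC(=O)CC(=O)OCC[Si](C)(C)C)[C@H](CCCO[Si](C)(C)C(C)(C)C)[C@@](C)(CC(=O)c2ccoc2Br)[C@@H]1C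
F2 | step 22 | C19 2-(trimethylsilyl)ethyl diazomalonate | CC(=O)O[C@@H]1C[C@H](COC(=O)C(=[N+]=[N-])C(=O)OCC[Si](C)(C)C)[C@H](CCCO[Si](C)(C)C(C)(C)C)[C@@](C)(CC(=O)c2ccoc2Br)[C@@H]1C
F3 | step 22 | spiro α-[2-(trimethylsilyl)ethoxycarbonyl]-γ-lactone (C4 epimers) | CC(=O)O[C@@H]1C[C@]2(COC(=O)C2C(=O)OCC[Si](C)(C)C)[C@H](CCCO[Si](C)(C)C(C)(C)C)[C@@](C)(CC(=O)c3ccoc3Br)[C@@H]1C
F4 | step 22 | spiro α-carboxy-γ-lactone with free C3 alcohol | CC(=O)O[C@@H]1C[C@]2(COC(=O)C2C(O)=O)[C@H](CCCO)[C@@](C)(CC(=O)c3ccoc3Br)[C@@H]1C
F5 | step 22 | spiro α-carboxy-γ-lactone C3 aldehyde | CC(=O)O[C@@H]1C[C@]2(COC(=O)C2C(O)=O)[C@H](CCC=O)[C@@](C)(CC(=O)c3ccoc3Br)[C@@H]1C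
F6 | step 14 | tert-butyl ester Michael adduct, C7 silyl enol ether | CC(C)(C)[Si](C)(C)OC1=C[C@](C)(CC(=O)OC(C)(C)C)[C@@H](CCCO[Si](C)(C)C(C)(C)C)[C@@H](CO[Si](CC)(CC)CC)C1
F7 | step 14 | tert-butyl β-keto ester (C11 epimers) | CC(C)(C)[Si](C)(C)OC1=C[C@](C)(C(C(=O)c2ccoc2Br)C(=O)OC(C)(C)C)[C@@H](CCCO[Si](C)(C)C(C)(C)C)[C@@H](CO[Si](CC)(CC)CC)C1
F8 | step 26 | C2 allylic bromide of 34 (C2 epimers) | CC(=O)O[C@@H]1C[C@@]23COC(=O)C2=CC(Br)C[C@@H]3[C@@](C)(CC(=O)c4ccoc4Br)[C@@H]1C
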